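**Retrosynthetic overview**
1. Target 27 ← bicyclic dienol 18 by late oxygenation: C6 anisoylation, hydroxyl-directed C8=C9 epoxidation, 1,3-anti reduction of a C6 ketone, SmI2 opening of a 4β,5β-epoxy ketone, hydroxyl-directed epoxidation of C4=C5.
2. 18 ← lithium 2-(cycloheptadienyl)-2-isopropylcyclopropoxide 17 by an alkoxide-accelerated vinylcyclopropane [1,3] shift: break C2–C4, make C1–C2. This closes the cyclopentane (second ring) onto the existing seven-membered ring.
3. 17 ← silyloxycyclopropane 16 ← Simmons–Smith reaction of a silyl dienol ether ← aldehyde ← hydroboration of triene 11 ← Negishi coupling of alkenyl bromide 7 with the isopropylvinyl unit of 8.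
4. 7 ← CBS reduction of 2-bromodienone 5 ← dibromocarbene ring expansion of the Birch diene of 2,5-dimethylanisole (seven-membered ring formed first; C6 is the only centre set by a reagent).
5. Feature used: the cyclopentane C1–C5 has oxygen on C2 beside the quaternary fusion carbon C1 and isopropyl on C4, which is the pattern of a cyclopent-3-enol formed from a 2-vinylcyclopropanol.

Key step: step 11

Locants: daucane numbering throughout (C1 methyl-bearing fusion carbon; C2, C3, C4 cyclopentane carbons with isopropyl on C4; C5 fusion carbon; C6–C10 seven-membered ring with methyl on C8). In the bicyclic compounds β is the face of the C1 methyl group.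

Assumption 1: the lithium cyclopropoxide is taken to rearrange through a ring-opened oxy-allyl species, so the enol ether geometry of 15 and the cyclopropane configuration at C2 and C4 of 16 and 17 need not be uniform; these three are drawn as the single isomer with oxygen cis to the ring.

Assumption 2: ring closure is taken to give the 2α-carbinol; if the C2 oxygen came out β, step 12 would be run with inversion (Mitsunobu reaction with acetic acid) to reach the same acetate 19.

**Route**

Step 1
Reactants: 1 2,5-dimethylanisole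
Product: 2 1-methoxy-2,5-dimethylcyclohexa-1,4-diene
Conditions: Li, NH3(l), THF, t-BuOH, −78 → −33 °C; NH4Cl
Reagents that add atoms: none
Why: Birch reduction of an alkoxyarene protonates the unsubstituted positions ortho and meta to the donor, so methoxy and both methyl groups stay on the two isolated double bonds.

Step 2
Reactants: 2 1-methoxy-2,5-dimethylcyclohexa-1,4-diene; 3 bromoform
Product: 4 7,7-dibromo-1-methoxy-3,6-dimethylbicyclo[4.1.0]hept-3-ene (racemic, cis-fused)
Conditions: KOt-Bu, pentane, −20 → 0 °C
Reagents that add atoms: none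
Why: Cheletropic [2+1] addition of dibromocarbene (α-elimination of bromoform) should occur at the enol ether double bond, the most electron-rich alkene, and the ring fusion is necessarily cis.

Step 3
Reactants: 4 7,7-dibromo-1-methoxy-3,6-dimethylbicyclo[4.1.0]hept-3-ene (used crude)
Product: 5 2-bromo-3,6-dimethylcyclohepta-2,5-dien-1-one
Conditions: AgNO3, NaHCO3, acetone–H2O, 0 → 20 °C, dark
Reagents that add atoms: water, O
Why: Silver-assisted loss of bromide with disrotatory cyclopropyl-to-allyl cation ring opening (gem-dibromocyclopropane ring expansion) gives a methoxy-stabilised 2-bromoallyl cation that water turns into the 2-bromo enone, and buffering at low temperature should keep the skipped dienone from losing HBr to a tropone.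

Step 4
Reactants: 5 2-bromo-3,6-dimethylcyclohepta-2,5-dien-1-one
Product: 6 (1S)-2-bromo-3,6-dimethylcyclohepta-2,5-dien-1-ol
Conditions: (R)-2-methyl-CBS-oxazaborolidine [(R)-1-methyl-3,3-diphenyltetrahydro-1H,3H-pyrrolo[1,2-c][1,3,2]oxazaborole] (20 mol %), catecholborane, toluene, −78 °C; aqueous NaOH work-up
Reagents that add atoms: none
Why: Corey–Bakshi–Shibata reduction in which the 2-bromoalkenyl arm is the large carbonyl substituent, so the (R)-catalyst should give the (S)-carbinol (as it gives (S)-1-phenylethanol), while catecholborane at −78 °C leaves the alkenes alone.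

Step 5
Reactants: 6 (1S)-2-bromo-3,6-dimethylcyclohepta-2,5-dien-1-ol
Product: 7 {[(1S)-2-bromo-3,6-dimethylcyclohepta-2,5-dien-1-yl]oxy}(tert-butyl)dimethylsilane
Conditions: TBSCl, imidazole, DMF, 20 °C
Reagents that add atoms: tert-butyldimethylsilyl chloride, CC(C)(C)[Si](C)(C)Cl
Why: Imidazole-promoted silylation of a secondary allylic alcohol; the bulky silyl ether later shields the β face at C6.

Step 6
Reactants: 7 {[(1S)-2-bromo-3,6-dimethylcyclohepta-2,5-dien-1-yl]oxy}(tert-butyl)dimethylsilane; 8 2-bromo-3-methylbut-1-ene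
Product: 11 tert-butyl{[(1S)-3,6-dimethyl-2-(3-methylbut-1-en-2-yl)cyclohepta-2,5-dien-1-yl]oxy}dimethylsilane, via (3-methylbut-1-en-2-yl)magnesium bromide 9 (not isolated), via (3-methylbut-1-en-2-yl)zinc chloride 10 (not isolated)
Conditions: 8, Mg, THF; ZnCl2; then 7, Pd(P(t-Bu)3)2 (5 mol %), THF–NMP, 25 → 60 °C
Reagents that add atoms: none
Why: Negishi cross-coupling, in which zerovalent palladium carrying tri-tert-butylphosphine should insert into the hindered tetrasubstituted alkenyl bromide and the neutral alkenylzinc reagent transfers the isopropylvinyl group without touching the silyl ether.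

Step 7
Reactants: 11 tert-butyl{[(1S)-3,6-dimethyl-2-(3-methylbut-1-en-2-yl)cyclohepta-2,5-dien-1-yl]oxy}dimethylsilane
Product: 13 2-[(7S)-7-(tert-butyldimethylsilyloxy)-2,5-dimethylcyclohepta-1,4-dien-1-yl]-3-methylbutan-1-ol (both epimers at the carbon bearing isopropyl), via B-alkyl-9-borabicyclononane adduct 12 (not isolated)
Conditions: 9-BBN, THF, 0 → 50 °C; then NaOH, H2O2, 0 °C
Reagents that add atoms: hydrogen peroxide, OO
Why: Brown hydroboration–oxidation with 9-BBN is selective for the terminal 1,1-disubstituted alkene over the tri- and tetrasubstituted ring alkenes and puts oxygen on the terminal carbon; the uncontrolled new centre becomes trigonal again in step 9.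

Step 8
Reactants: 13 2-[(7S)-7-(tert-butyldimethylsilyloxy)-2,5-dimethylcyclohepta-1,4-dien-1-yl]-3-methylbutan-1-ol
Product: 14 2-[(7S)-7-(tert-butyldimethylsilyloxy)-2,5-dimethylcyclohepta-1,4-dien-1-yl]-3-methylbutanal
Conditions: Dess–Martin periodinane, pyridine, CH2Cl2, 0 → 20 °C
Reagents that add atoms: none
Why: Dess–Martin oxidation stops at the aldehyde under buffered, non-enolising conditions.

Step 9
Reactants: 14 2-[(7S)-7-(tert-butyldimethylsilyloxy)-2,5-dimethylcyclohepta-1,4-dien-1-yl]-3-methylbutanal
Product: 15 tert-butyl{[(1S)-3,6-dimethyl-2-[(1Z)-3-methyl-1-(trimethylsilyloxy)but-1-en-2-yl]cyclohepta-2,5-dien-1-yl]oxy}dimethylsilane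
Conditions: TMSOTf, Et3N, CH2Cl2, 0 → 20 °C
Reagents that add atoms: trimethylsilyl trifluoromethanesulfonate, C[Si](C)(C)OS(=O)(=O)C(F)(F)F
Why: Soft enolisation (silyl triflate with amine base) removes the single α-hydrogen and should give the conjugated 1-silyloxy diene; either geometry is usable because this configuration is lost in step 11.

Step 10
Reactants: 15 tert-butyl{[(1S)-3,6-dimethyl-2-[(1Z)-3-methyl-1-(trimethylsilyloxy)but-1-en-2-yl]cyclohepta-2,5-dien-1-yl]oxy}dimethylsilane
Product: 16 tert-butyl{[(1S)-3,6-dimethyl-2-[(1R,2S)-1-isopropyl-2-(trimethylsilyloxy)cyclopropyl]cyclohepta-2,5-dien-1-yl]oxy}dimethylsilane (the key-step precursor as its O-trimethylsilyl ether)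
Conditions: Et2Zn, CH2I2, CH2Cl2, 0 °C; pyridine quench; chromatography on Et3N-deactivated silica
Reagents that add atoms: diiodomethane, ICI
Why: Furukawa-modified Simmons–Smith cyclopropanation, in which the electrophilic zinc carbenoid should react at the electron-rich silyl enol ether double bond rather than at the hindered tetrasubstituted or the isolated trisubstituted ring alkene, with syn addition that keeps oxygen cis to the ring; the facial outcome at C4 is of no consequence.

Step 11
Reactants: 16 tert-butyl{[(1S)-3,6-dimethyl-2-[(1R,2S)-1-isopropyl-2-(trimethylsilyloxy)cyclopropyl]cyclohepta-2,5-dien-1-yl]oxy}dimethylsilane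
Product: 18 6β-(tert-butyldimethylsilyloxy)dauca-4,8-dien-2α-ol, via lithium cyclopropoxide 17 (not isolated)
Conditions: MeLi, THF, −78 → 25 °C (HMPA or gentle warming if slow); then H2O
Reagents that add atoms: none
Why: MeLi attacks the unhindered trimethylsilyl group (the TBS ether is inert) and releases lithium cyclopropoxide 17, whose oxyanion weakens the C2–C4 bond; this bond cleaves with relief of ring strain to an oxy-substituted allyl species spread over C4–C5–C1, and C2 then bonds to the distal terminus C1. The closest known reaction is the alkoxide-accelerated vinylcyclopropane rearrangement of lithium 2-vinylcyclopropoxides to cyclopent-3-enols near room temperature; the fully substituted terminus C1 is the new demand made here. The cyclopentene ring closes by a formal [1,3]-sigmatropic shift of C2 from C4 to C1 (seen stepwise, a 5-exo-trig addition of the allyl terminus to the C2 carbonyl). C1 is controlled by C6: allylic strain with the substituents on C4 of the allyl system holds the C6–H bond in the allyl plane and the OTBS group perpendicular to it on the β face, so C2 should arrive on the α face and the methyl group end up β, cis to the silyloxy group. C2 is set in the same closure, with its oxygen expected on the open α side away from the C1 methyl group. The step needs bond formation at C1 rather than re-closure at C4 or protonation of the opened species; re-closure is reversible, the aprotic lithium medium offers no proton, and the five-membered alkoxide is the thermodynamic sink.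

Step 12
Reactants: 18 6β-(tert-butyldimethylsilyloxy)dauca-4,8-dien-2α-ol
Product: 19 6β-(tert-butyldimethylsilyloxy)dauca-4,8-dien-2α-yl acetate
Conditions: Ac2O, DMAP, pyridine, CH2Cl2, 20 °C
Reagents that add atoms: acetic anhydride, CC(=O)OC(C)=O
Why: DMAP-catalysed acylation of the hindered secondary alcohol, which also removes the C2 hydroxyl as a directing group before the metal-directed epoxidation.

Step 13
Reactants: 19 6β-(tert-butyldimethylsilyloxy)dauca-4,8-dien-2α-yl acetate
Product: 20 6β-hydroxydauca-4,8-dien-2α-yl acetate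
Conditions: HF·pyridine, pyridine, THF, 0 → 20 °C
Reagents that add atoms: none
Why: Fluoride-mediated cleavage of the silyl ether (Si–F bond formation) under buffered conditions that should leave the acetate and the allylic alcohol intact.

Step 14
Reactants: 20 6β-hydroxydauca-4,8-dien-2α-yl acetate
Product: 21 4β,5β-epoxy-6β-hydroxydauc-8-en-2α-yl acetate
Conditions: VO(acac)2 (5 mol %), t-BuOOH, CH2Cl2, 0 °C
Reagents that add atoms: tert-butyl hydroperoxide, CC(C)(C)OO
Why: Sharpless-type vanadium-catalysed hydroxyl-directed epoxidation, in which the peroxide bound with the pseudoaxial 6β-alcohol is delivered to the β face of the allylic C4=C5 bond much faster than to the homoallylic C8=C9 bond, which sets the C4–O bond β.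

Step 15
Reactants: 21 4β,5β-epoxy-6β-hydroxydauc-8-en-2α-yl acetate
Product: 22 4β,5β-epoxy-6-oxodauc-8-en-2α-yl acetate
Conditions: Dess–Martin periodinane, pyridine, CH2Cl2, 0 → 20 °C
Reagents that add atoms: none
Why: Dess–Martin oxidation of the secondary epoxy alcohol to the α,β-epoxy ketone under buffered conditions that should not open the epoxide.

Step 16
Reactants: 22 4β,5β-epoxy-6-oxodauc-8-en-2α-yl acetate
Product: 23 4β-hydroxy-6-oxo-5α-dauc-8-en-2α-yl acetate
Conditions: SmI2, THF–MeOH, −78 °C
Reagents that add atoms: none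
Why: Reductive cleavage of the α,β-epoxy ketone by SmI2 (ketyl formation, Cα–O scission, second electron) gives the samarium enolate of the aldol, which methanol should protonate at C5 on the α face, away from the C1 methyl group and the samarium-bound C4 alkoxide, to give the trans-fused ketone with the 4β-hydroxyl retained.

Step 17
Reactants: 23 4β-hydroxy-6-oxo-5α-dauc-8-en-2α-yl acetate
Product: 24 4β,6α-dihydroxy-5α-dauc-8-en-2α-yl acetate
Conditions: Me4NBH(OAc)3, MeCN–AcOH, −30 °C
Reagents that add atoms: none
Why: Evans–Saksena reduction, in which the C4 hydroxyl exchanges onto boron and the acetoxyborohydride delivers hydride within the molecule to the β face of the C6 ketone, giving the 4β,6α (1,3-anti) diol.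

Step 18
Reactants: 24 4β,6α-dihydroxy-5α-dauc-8-en-2α-yl acetate
Product: 25 8α,9α-epoxy-4β,6α-dihydroxy-5α-daucan-2α-yl acetate
Conditions: VO(acac)2 (5 mol %), t-BuOOH, CH2Cl2, 0 → 20 °C
Reagents that add atoms: tert-butyl hydroperoxide, CC(C)(C)OO
Why: Vanadium-catalysed homoallylic-alcohol-directed epoxidation should deliver oxygen to C8=C9 on the face of the 6α-hydroxyl, which is also the face away from the angular methyl group, giving the 8α,9α-epoxide.

Step 19
Reactants: 25 8α,9α-epoxy-4β,6α-dihydroxy-5α-daucan-2α-yl acetate; 26 4-methoxybenzoyl chloride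
Product: 27 2α-acetoxy-8α,9α-epoxy-4β-hydroxy-5α-daucan-6α-yl 4-methoxybenzoate (CNP0317703.1)
Conditions: Et3N, DMAP, CH2Cl2, 0 → 20 °C
Reagents that add atoms: none
Why: DMAP-catalysed acyl transfer is selective for the secondary C6 alcohol over the tertiary C4 alcohol, and the amine base protects the epoxide from HCl.

**Compound list**
1 | 2,5-dimethylanisole | COc1cc(C)ccc1C | starting material
2 | 1-methoxy-2,5-dimethylcyclohexa-1,4-diene | COC1=C(C)CC=C(C)C1 | intermediate
3 | bromoform | BrC(Br)Br | starting material
4 | 7,7-dibromo-1-methoxy-3,6-dimethylbicyclo[4.1.0]hept-3-ene (racemic, cis-fused; one enantiomer drawn) | CO[C@@]12CC(C)=CC[C@]1(C)C2(Br)Br | intermediate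
5 | 2-bromo-3,6-dimethylcyclohepta-2,5-dien-1-one | O=C1CC(C)=CCC(C)=C1Br | intermediate
6 | (1S)-2-bromo-3,6-dimethylcyclohepta-2,5-dien-1-ol | O[C@H]1CC(C)=CCC(C)=C1Br | intermediate
7 | {[(1S)-2-bromo-3,6-dimethylcyclohepta-2,5-dien-1-yl]oxy}(tert-butyl)dimethylsilane | CC(C)(C)[Si](C)(C)O[C@H]1CC(C)=CCC(C)=C1Br | intermediate
8 | 2-bromo-3-methylbut-1-ene | C=C(Br)C(C)C | starting material
9 | (3-methylbut-1-en-2-yl)magnesium bromide (not isolated) | C=C([Mg]Br)C(C)C | intermediate
10 | (3-methylbut-1-en-2-yl)zinc chloride (not isolated) | C=C([Zn]Cl)C(C)C | intermediate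
11 | tert-butyl{[(1S)-3,6-dimethyl-2-(3-methylbut-1-en-2-yl)cyclohepta-2,5-dien-1-yl]oxy}dimethylsilane | CC(C)(C)[Si](C)(C)O[C@H]1CC(C)=CCC(C)=C1C(=C)C(C)C | intermediate
12 | 9-{2-[(7S)-7-(tert-butyldimethylsilyloxy)-2,5-dimethylcyclohepta-1,4-dien-1-yl]-3-methylbutyl}-9-borabicyclo[3.3.1]nonane (not isolated; both epimers at the carbon bearing isopropyl) | CC(C)(C)[Si](C)(C)O[C@H]1CC(C)=CCC(C)=C1C(CB2C3CCCC2CCC3)C(C)C | intermediate
13 | 2-[(7S)-7-(tert-butyldimethylsilyloxy)-2,5-dimethylcyclohepta-1,4-dien-1-yl]-3-methylbutan-1-ol (both epimers at the carbon bearing isopropyl) | CC(C)(C)[Si](C)(C)O[C@H]1CC(C)=CCC(C)=C1C(CO)C(C)C | intermediate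
14 | 2-[(7S)-7-(tert-butyldimethylsilyloxy)-2,5-dimethylcyclohepta-1,4-dien-1-yl]-3-methylbutanal (both epimers) | CC(C)(C)[Si](C)(C)O[C@H]1CC(C)=CCC(C)=C1C(C=O)C(C)C | intermediate
15 | tert-butyl{[(1S)-3,6-dimethyl-2-[(1Z)-3-methyl-1-(trimethylsilyloxy)but-1-en-2-yl]cyclohepta-2,5-dien-1-yl]oxy}dimethylsilane (Z isomer drawn) | CC(C)(C)[Si](C)(C)O[C@H]1CC(C)=CCC(C)=C1/C(=C\O[Si](C)(C)C)C(C)C | intermediate
16 | tert-butyl{[(1S)-3,6-dimethyl-2-[(1R,2S)-1-isopropyl-2-(trimethylsilyloxy)cyclopropyl]cyclohepta-2,5-dien-1-yl]oxy}dimethylsilane (oxygen cis to the ring; isomer drawn) | CC(C)(C)[Si](C)(C)O[C@H]1CC(C)=CCC(C)=C1[C@]1(C(C)C)C[C@@H]1O[Si](C)(C)C | intermediate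
17 | lithium (1S,2R)-2-[(7S)-7-(tert-butyldimethylsilyloxy)-2,5-dimethylcyclohepta-1,4-dien-1-yl]-2-isopropylcyclopropan-1-olate (not isolated) | [Li+].CC(C)(C)[Si](C)(C)O[C@H]1CC(C)=CCC(C)=C1[C@]1(C(C)C)C[C@@H]1[O-] | intermediate
18 | 6β-(tert-butyldimethylsilyloxy)dauca-4,8-dien-2α-ol, i.e. (1R,4S,8aS)-4-(tert-butyldimethylsilyloxy)-6,8a-dimethyl-3-(propan-2-yl)-1,2,4,5,8,8a-hexahydroazulen-1-ol | CC(C)(C)[Si](C)(C)O[C@H]1CC(C)=CC[C@]2(C)[C@H](O)CC(C(C)C)=C12 | intermediate
19 | 6β-(tert-butyldimethylsilyloxy)dauca-4,8-dien-2α-yl acetate | CC(C)(C)[Si](C)(C)O[C@H]1CC(C)=CC[C@]2(C)[C@H](OC(C)=O)CC(C(C)C)=C12 | intermediate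
20 | 6β-hydroxydauca-4,8-dien-2α-yl acetate | O[C@H]1CC(C)=CC[C@]2(C)[C@H](OC(C)=O)CC(C(C)C)=C12 | intermediate
21 | 4β,5β-epoxy-6β-hydroxydauc-8-en-2α-yl acetate | O[C@H]1CC(C)=CC[C@]2(C)[C@H](OC(C)=O)C[C@@]3(C(C)C)O[C@@]123 | intermediate
22 | 4β,5β-epoxy-6-oxodauc-8-en-2α-yl acetate | O=C1CC(C)=CC[C@]2(C)[C@H](OC(C)=O)C[C@@]3(C(C)C)O[C@@]123 | intermediate
23 | 4β-hydroxy-6-oxo-5α-dauc-8-en-2α-yl acetate | O=C1CC(C)=CC[C@]2(C)[C@H](OC(C)=O)C[C@](O)(C(C)C)[C@@H]12 | intermediate
24 | 4β,6α-dihydroxy-5α-dauc-8-en-2α-yl acetate | O[C@@H]1CC(C)=CC[C@]2(C)[C@H](OC(C)=O)C[C@](O)(C(C)C)[C@@H]12 | intermediate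
25 | 8α,9α-epoxy-4β,6α-dihydroxy-5α-daucan-2α-yl acetate | O[C@@H]1C[C@]3(C)O[C@@H]3C[C@]2(C)[C@H](OC(C)=O)C[C@](O)(C(C)C)[C@@H]12 | intermediate
26 | 4-methoxybenzoyl chloride | COc1ccc(C(Cl)=O)cc1 | starting material
27 | (1S,2R,4S,5R,6R,8S,9R)-2-acetoxy-8,9-epoxy-4-hydroxydaucan-6-yl 4-methoxybenzoate (2α-OAc, 4β-OH, 5α-H, 6α-ester, 8α,9α-epoxide) | COc1ccc(C(=O)O[C@@H]2C[C@]3(C)O[C@@H]3C[C@]3(C)[C@H](OC(C)=O)C[C@](O)(C(C)C)[C@@H]23)cc1 | target

**Step count**
Total steps: 19. Longest linear sequence: 19 steps (from 1; the route is fully linear).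

**Steps most likely to fail**

1. Step 11 (key step). After ring opening, the allyl terminus may fail to add at the fully substituted C1, so the opened species re-closes or is protonated on work-up. Closure may also occur with poor facial control at C1. Fallback: the neutral thermal vinylcyclopropane-to-cyclopentene rearrangement of the silyl ether itself, known for 2-silyloxy vinylcyclopropanes. Setting out from 16, flash vacuum pyrolysis through a base-washed quartz tube at about 450 °C should give 2α-(trimethylsilyloxy)-6β-(tert-butyldimethylsilyloxy)dauca-4,8-diene F1. Brief treatment with K2CO3 in MeOH at 0 °C removes only the trimethylsilyl group, and the route is rejoined at 18.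

2. Step 16. The samarium enolate may be protonated at C5 from the β face, giving the cis ring fusion, or the tertiary aldol may lose water or undergo retro-aldol cleavage. Fallback: a semipinacol rearrangement of the 2,3-epoxy alcohol with 1,2-hydride shift, which fixes C5 stereospecifically instead of by protonation. Setting out from 21, a Lewis acid (ZnBr2 or BF3·OEt2, CH2Cl2, −40 → 0 °C) opens the C5–O bond while the α C6–H bond, antiperiplanar to it, migrates to C5 with inversion and C6 becomes the ketone. This gives 23 directly with 5α-H and the 4β-hydroxyl, makes steps 15 and 16 unnecessary, and passes through no compound outside the list (F0).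

3. Step 10. Carbenoid transfer to the hindered enol ether may be slow, with competing cyclopropanation of C8=C9, or the zinc iodide formed may cleave or open the silyloxycyclopropane. Fallback: add the oxygen-bearing carbon as a carbene to the alkene of the triene instead. Setting out from 11, chloromethyl 2-chloroethyl ether and lithium 2,2,6,6-tetramethylpiperidide (Et2O, −20 → 20 °C) generate (2-chloroethoxy)carbenoid, which should add to the 1,1-disubstituted alkene to give tert-butyl{[(1S)-2-[2-(2-chloroethoxy)-1-isopropylcyclopropyl]-3,6-dimethylcyclohepta-2,5-dien-1-yl]oxy}dimethylsilane F2. n-BuLi (THF–HMPA, 0 → 20 °C) strips the chloroethyl group (dehydrochlorination to the vinyl ether, then loss of ethyne) and forms lithium alkoxide 17 in the flask, where the route is rejoined inside step 11. Steps 7 to 10 are bypassed.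

**Further compounds**
F1 | step 11 | 2α-(trimethylsilyloxy)-6β-(tert-butyldimethylsilyloxy)dauca-4,8-diene | CC(C)(C)[Si](C)(C)O[C@H]1CC(C)=CC[C@]2(C)[C@H](O[Si](C)(C)C)CC(C(C)C)=C12
F0 | step 16 | none | none
F2 | step 10 | tert-butyl{[(1S)-2-[2-(2-chloroethoxy)-1-isopropylcyclopropyl]-3,6-dimethylcyclohepta-2,5-dien-1-yl]oxy}dimethylsilane (isomer with oxygen cis to the ring drawn) | CC(C)(C)[Si](C)(C)O[C@H]1CC(C)=CCC(C)=C1[C@]1(C(C)C)C[C@@H]1OCCCl
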